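Ring A is disconnected at C4a–C5. Its meta oxygens at C6 and C8, next to the aryl-bearing C5, mark it as a folded C4a–C8a–C8–C7–C6–C5 poly-β-carbonyl chain. A base-mediated aldol of a 1,3,5-triketone, in which the naphthyl-bearing C5 methylene adds to the ring B ketone carbon (C4a), closes and aromatizes ring A in one operation; the C5–C1′ biaryl bond is carried in as a CH2–aryl bond, so no cross-coupling is needed. The precursor is a Boc-protected (2S)-2-methyl-4-piperidone with a 4-naphthyl-3-oxobutanoyl chain on the ring carbon next to NCH2. It is assembled from a 5-acetyl-4-piperidone dianion and an ethyl naphthylacetate. Its stereocentre, bought with the piperidone, becomes C3.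

Key step: step 9

Assumption: the target structure does not define the configuration of the hindered C5–C1′ axis; it is left uncontrolled, so 19, 20 and 21 are expected as mixtures of atropisomers about this axis, each (3S).

Numbering: 12–17 use piperidine numbering, 18–21 isoquinoline numbering (piperidine C2, C3, C4, C5, C6 become C3, C4, C4a, C8a, C1).

Step 1
Reactants: 1 2-methoxy-4-methylbenzoic acid
Product: 3 N,N-diethyl-2-methoxy-4-methylbenzamide, via acid chloride 2 (not isolated)
Conditions: (COCl)2, DMF (cat.), CH2Cl2, 0 °C → rt; then Et2NH (2.5 equiv), CH2Cl2, 0 °C → rt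
Reagents that add atoms: diethylamine, CCNCC
Why: Acyl chloride formation and Schotten–Baumann-type amidation install the tertiary diethylamide, the directing group needed for the next two steps.

Step 2
Reactants: 3 N,N-diethyl-2-methoxy-4-methylbenzamide
Product: 6 N,N-diethyl-2-methoxy-4-methyl-6-(prop-2-en-1-yl)benzamide, via aryllithium 4 (not isolated), via arylmagnesium bromide 5 (not isolated)
Conditions: s-BuLi, TMEDA, THF, −78 °C; MgBr2·OEt2, −78 → 0 °C; allyl bromide, 0 °C → rt
Reagents that add atoms: allyl bromide, C=CCBr
Why: Directed ortho-metalation: the diethylamide outranks the methoxy group as director, so s-BuLi/TMEDA removes the only free ortho hydrogen (H-6), and transmetalation to magnesium lets the aryl nucleophile displace bromide from allyl bromide without proton transfer.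

Step 3
Reactants: 6 N,N-diethyl-2-methoxy-4-methyl-6-(prop-2-en-1-yl)benzamide
Product: 8 8-methoxy-6-methylnaphthalen-1-ol, via naphthalenone 7 (not isolated)
Conditions: LiN(i-Pr)2 (2.5 equiv), THF, −78 °C → rt; then 1 M HCl
Reagents that add atoms: none
Why: Anionic benzannulation (intramolecular acylation of an allyl anion): the base removes a benzylic/allylic proton, the terminal carbon of the allyl anion attacks the neighbouring amide carbonyl, diethylamide leaves and naphthalenone 7 tautomerizes to the naphthol, which fixes the new oxygen peri to the methoxy group and leaves the former benzylic carbon as the free para position C4.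

Step 4
Reactants: 8 8-methoxy-6-methylnaphthalen-1-ol
Product: 9 4-bromo-8-methoxy-6-methylnaphthalen-1-ol
Conditions: NBS (1.0 equiv), MeCN, −20 → 0 °C
Reagents that add atoms: N-bromosuccinimide, O=C1CCC(=O)N1Br
Why: Electrophilic aromatic bromination: the free hydroxyl, hydrogen-bonded to the peri methoxy oxygen, makes its own ring the more electron-rich one, and NBS in MeCN at low temperature should enter para to it (C4) rather than ortho (C2), which is why bromination is placed before O-methylation, after which the two rings would no longer be differentiated.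

Step 5
Reactants: 9 4-bromo-8-methoxy-6-methylnaphthalen-1-ol
Product: 10 1-bromo-4,5-dimethoxy-7-methylnaphthalene
Conditions: Me2SO4, K2CO3, acetone, reflux
Reagents that add atoms: dimethyl sulfate, COS(=O)(=O)OC
Why: Williamson O-methylation of the naphthoxide with a hard methylating agent; no other acidic site is present.

Step 6
Reactants: 10 1-bromo-4,5-dimethoxy-7-methylnaphthalene
Product: 11 ethyl 2-(4,5-dimethoxy-7-methylnaphthalen-1-yl)acetate
Conditions: BrZnCH2CO2Et (from BrCH2CO2Et, Zn dust, THF), Pd2(dba)3 (2 mol %), XPhos (8 mol %), THF, 65 °C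
Reagents that add atoms: ethyl bromoacetate, CCOC(=O)CBr (used as its zinc reagent, CCOC(=O)C[Zn]Br)
Why: Negishi-type cross-coupling of a Reformatsky reagent: oxidative addition of the electron-rich aryl bromide to zerovalent palladium carrying the bulky biarylphosphine, transmetalation of the zinc ester enolate and reductive elimination give the arylacetate directly as an ethyl ester that can act as acyl donor in step 8.

Step 7
Reactants: 12 tert-butyl (S)-2-methyl-4-oxopiperidine-1-carboxylate
Product: 15 tert-butyl (2S)-5-acetyl-2-methyl-4-oxopiperidine-1-carboxylate, via enamine 13 (not isolated), via acetyl enaminone 14 (not isolated)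
Conditions: pyrrolidine, 4 Å MS, PhMe, rt; evaporate; Ac2O, dioxane, rt; then 10% aq. AcOH, rt
Reagents that add atoms: acetic anhydride, CC(=O)OC(C)=O
Why: Stork enamine acylation: the pyrrolidine enamine is acetylated at carbon and mild aqueous hydrolysis releases the β-diketone; acylation is expected at C5 because the 2-methyl group, held axial by allylic 1,3-strain with the carbamate, screens C3, and forming the enamine at room temperature avoids heating the β-amino ketone, so C2 should keep its (S) configuration.

Step 8
Reactants: 15 tert-butyl (2S)-5-acetyl-2-methyl-4-oxopiperidine-1-carboxylate; 11 ethyl 2-(4,5-dimethoxy-7-methylnaphthalen-1-yl)acetate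
Product: 17 tert-butyl (2S)-5-[4-(4,5-dimethoxy-7-methylnaphthalen-1-yl)-3-oxobutanoyl]-2-methyl-4-oxopiperidine-1-carboxylate, via dilithium dienolate 16 (not isolated)
Conditions: 15 (2.5 equiv), LiN(i-Pr)2 (5.2 equiv), THF, −78 → 0 °C; then 11 (1 equiv), −78 → 0 °C; AcOH, −78 °C
Reagents that add atoms: none
Why: γ-Acylation of a 1,3-diketone dianion (Claisen-type condensation): the second equivalent of amide base removes a proton from the terminal acetyl CH3, this more reactive carbanion end attacks the ester carbonyl, the excess dianion serves as base for the more acidic triketone formed, and the C2 stereocentre is not touched at low temperature.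

Step 9
Reactants: 17 tert-butyl (2S)-5-[4-(4,5-dimethoxy-7-methylnaphthalen-1-yl)-3-oxobutanoyl]-2-methyl-4-oxopiperidine-1-carboxylate
Product: 19 tert-butyl (S)-5-(4,5-dimethoxy-7-methylnaphthalen-1-yl)-6,8-dihydroxy-3-methyl-3,4-dihydroisoquinoline-2(1H)-carboxylate, via aldol adduct 18 (not isolated)
Conditions: KOH (2 M aq., 5 equiv), MeOH, N2, 0 °C → rt; then AcOH to pH 6
Reagents that add atoms: none
Why: Hydroxide converts the triketone into its enolates; the one formed by removing a proton from the C5 methylene (activated by the C6 carbonyl and the naphthyl group) adds to the ring B carbonyl carbon C4a, and the β-hydroxy ketone 18 loses water (E1cB) and enolizes to the aromatic 6,8-diol. The closest known reaction type is the biomimetic aldol cyclization of 3,5,7-triketones to resorcinols (orcinol-type polyketide folding). Ring A closes in the 6-(enolendo)-exo-trig mode. No new stereocentre remains: the centres created at C4a, C5 and C8a in 18 are erased on aromatization, and C3 is not involved. The step needs C5, not the ring B methylene C4, to act as nucleophile, and this is secured by the substrate: closure through C4 would give a bridged bicyclo[3.3.1] ketol that cannot aromatize and reverts, closure through C7 would give a four-membered ring, and irreversible aromatization drains the equilibria through the C5 pathway. Degassed aqueous methanol at or below room temperature, where the β-dicarbonyl units sit as enolates, is meant to keep retro-Claisen cleavage and β-elimination of the carbamate nitrogen (which would open ring B or scramble C3) slower than ring closure.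

Step 10
Reactants: 19 tert-butyl (S)-5-(4,5-dimethoxy-7-methylnaphthalen-1-yl)-6,8-dihydroxy-3-methyl-3,4-dihydroisoquinoline-2(1H)-carboxylate
Product: 20 tert-butyl (S)-5-(4,5-dimethoxy-7-methylnaphthalen-1-yl)-6,8-dimethoxy-3-methyl-3,4-dihydroisoquinoline-2(1H)-carboxylate
Conditions: Me2SO4, K2CO3, acetone, reflux
Reagents that add atoms: dimethyl sulfate, COS(=O)(=O)OC
Why: Williamson O-methylation of both phenols (the hard electrophile favours O- over C-methylation of the resorcinol); the carbamate nitrogen has no N–H and C3 is not affected.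

Step 11
Reactants: 20 tert-butyl (S)-5-(4,5-dimethoxy-7-methylnaphthalen-1-yl)-6,8-dimethoxy-3-methyl-3,4-dihydroisoquinoline-2(1H)-carboxylate
Product: 21 (3S)-5-(4,5-dimethoxy-7-methylnaphthalen-1-yl)-6,8-dimethoxy-3-methyl-1,2,3,4-tetrahydroisoquinoline
Conditions: HCl (4 M in dioxane), CH2Cl2, 0 °C → rt; then 1 M NaOH
Reagents that add atoms: none
Why: Acidolysis of the tert-butyl carbamate (loss of the tert-butyl cation as isobutene, then decarboxylation) frees the secondary amine; the aryl methyl ethers and the C3 stereocentre are inert to HCl at room temperature.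

Compound list
1 | 2-methoxy-4-methylbenzoic acid | COc1cc(C)ccc1C(=O)O | starting material
2 | 2-methoxy-4-methylbenzoyl chloride | COc1cc(C)ccc1C(=O)Cl | intermediate (not isolated)
3 | N,N-diethyl-2-methoxy-4-methylbenzamide | CCN(CC)C(=O)c1ccc(C)cc1OC | intermediate
4 | N,N-diethyl-2-lithio-6-methoxy-4-methylbenzamide | CCN(CC)C(=O)c1c([Li])cc(C)cc1OC | intermediate (not isolated)
5 | [2-(diethylcarbamoyl)-3-methoxy-5-methylphenyl]magnesium bromide | CCN(CC)C(=O)c1c([Mg]Br)cc(C)cc1OC | intermediate (not isolated)
6 | N,N-diethyl-2-methoxy-4-methyl-6-(prop-2-en-1-yl)benzamide | CCN(CC)C(=O)c1c(CC=C)cc(C)cc1OC | intermediate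
7 | 8-methoxy-6-methylnaphthalen-1(2H)-one | COc1cc(C)cc2C=CCC(=O)c12 | intermediate (not isolated)
8 | 8-methoxy-6-methylnaphthalen-1-ol | COc1cc(C)cc2cccc(O)c12 | intermediate
9 | 4-bromo-8-methoxy-6-methylnaphthalen-1-ol | COc1cc(C)cc2c(Br)ccc(O)c12 | intermediate
10 | 1-bromo-4,5-dimethoxy-7-methylnaphthalene | COc1ccc(Br)c2cc(C)cc(OC)c12 | intermediate
11 | ethyl 2-(4,5-dimethoxy-7-methylnaphthalen-1-yl)acetate | CCOC(=O)Cc1ccc(OC)c2c(OC)cc(C)cc12 | intermediate
12 | tert-butyl (S)-2-methyl-4-oxopiperidine-1-carboxylate | C[C@H]1CC(=O)CCN1C(=O)OC(C)(C)C | starting material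
13 | tert-butyl (S)-2-methyl-4-(pyrrolidin-1-yl)-3,6-dihydropyridine-1(2H)-carboxylate (enamine, double bond C4=C5) | C[C@H]1CC(N2CCCC2)=CCN1C(=O)OC(C)(C)C | intermediate (not isolated)
14 | tert-butyl (S)-5-acetyl-2-methyl-4-(pyrrolidin-1-yl)-3,6-dihydropyridine-1(2H)-carboxylate | C[C@H]1CC(N2CCCC2)=C(C(C)=O)CN1C(=O)OC(C)(C)C | intermediate (not isolated)
15 | tert-butyl (2S)-5-acetyl-2-methyl-4-oxopiperidine-1-carboxylate (C5 enolized; drawn as the diketo tautomer) | CC(C)(C)OC(=O)N1CC(C(C)=O)C(=O)C[C@@H]1C | intermediate
16 | dilithium dienolate of 15 (ring enolate O–Li at C4, terminal enolate C(=CH2)O–Li; 2S) | CC(C)(C)OC(=O)N1CC(C(=C)O[Li])=C(O[Li])C[C@@H]1C | intermediate (not isolated)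
17 | tert-butyl (2S)-5-[4-(4,5-dimethoxy-7-methylnaphthalen-1-yl)-3-oxobutanoyl]-2-methyl-4-oxopiperidine-1-carboxylate (C5 enolized; drawn as the triketo tautomer) | CC(C)(C)OC(=O)N1CC(C(=O)CC(=O)Cc2ccc(OC)c3c(OC)cc(C)cc23)C(=O)C[C@@H]1C | intermediate (key-step precursor)
18 | tert-butyl (3S)-5-(4,5-dimethoxy-7-methylnaphthalen-1-yl)-4a-hydroxy-3-methyl-6,8-dioxooctahydroisoquinoline-2(1H)-carboxylate (mixture at C4a, C5, C8a) | CC(C)(C)OC(=O)N1CC2C(=O)CC(=O)C(c3ccc(OC)c4c(OC)cc(C)cc34)C2(O)C[C@@H]1C | intermediate (not isolated)
19 | tert-butyl (S)-5-(4,5-dimethoxy-7-methylnaphthalen-1-yl)-6,8-dihydroxy-3-methyl-3,4-dihydroisoquinoline-2(1H)-carboxylate | CC(C)(C)OC(=O)N1Cc2c(O)cc(O)c(-c3ccc(OC)c4c(OC)cc(C)cc34)c2C[C@@H]1C | intermediate (key-step product)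
20 | tert-butyl (S)-5-(4,5-dimethoxy-7-methylnaphthalen-1-yl)-6,8-dimethoxy-3-methyl-3,4-dihydroisoquinoline-2(1H)-carboxylate | COc1cc(OC)c(-c2ccc(OC)c3c(OC)cc(C)cc23)c2c1CN(C(=O)OC(C)(C)C)[C@@H](C)C2 | intermediate
21 | (3S)-5-(4,5-dimethoxy-7-methylnaphthalen-1-yl)-6,8-dimethoxy-3-methyl-1,2,3,4-tetrahydroisoquinoline | COc1cc(OC)c(-c2ccc(OC)c3c(OC)cc(C)cc23)c2c1CN[C@@H](C)C2 | target

Total step count: 11.
Longest linear sequence: 10 steps (steps 1–6, then 8–11).

Steps most likely to fail

Step 9. What may go wrong: addition of the crowded, naphthyl-substituted C5 enolate to the ring B ketone may be too slow, so that hydroxide-induced retro-Claisen cleavage of the side chain or opening of ring B by expulsion of the carbamate nitrogen overtakes ring closure. Fallback (sets out from 15 and from 10, comes back at 20): the aryl group is taken out of the ring closure and the biaryl bond is made afterwards by cross-coupling. The dianion 16, made from 15 as in step 8, is acetylated with N-methoxy-N-methylacetamide to give tert-butyl (2S)-2-methyl-4-oxo-5-(3-oxobutanoyl)piperidine-1-carboxylate F1. KOH in aqueous MeOH then closes ring A through the unhindered methyl carbanion and gives tert-butyl (S)-6,8-dihydroxy-3-methyl-3,4-dihydroisoquinoline-2(1H)-carboxylate F2. Me2SO4/K2CO3 in acetone gives tert-butyl (S)-6,8-dimethoxy-3-methyl-3,4-dihydroisoquinoline-2(1H)-carboxylate F3. NBS in MeCN at 0 °C should brominate C5, which is activated by both methoxy groups and less hindered than C7 between them, to give tert-butyl (S)-5-bromo-6,8-dimethoxy-3-methyl-3,4-dihydroisoquinoline-2(1H)-carboxylate F4. In parallel, 10 is converted (n-BuLi, THF, −78 °C; B(OMe)3; aqueous HCl) into (4,5-dimethoxy-7-methylnaphthalen-1-yl)boronic acid F5. Suzuki–Miyaura coupling of F4 with F5 (Pd(OAc)2, SPhos, K3PO4, PhMe–H2O, 100 °C) forms the C5–C1′ bond and gives 20.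

Step 8. What may go wrong: proton transfer from the acidic benzylic CH2 of ester 11 to the dianion may outrun addition to the ester carbonyl, so that both partners are returned after the quench or the ester enolate self-condenses. Fallback (sets out from 11 and from 15, comes back at 17): the acylation is replaced by an aldol addition followed by oxidation. Ester 11 is reduced with i-Bu2AlH (CH2Cl2, −78 °C) to 2-(4,5-dimethoxy-7-methylnaphthalen-1-yl)acetaldehyde F6. The dianion 16, made from 15 as in step 8, adds through its terminal carbon to F6 at −78 °C, where the far more electrophilic aldehyde should be attacked faster than it is deprotonated. This gives tert-butyl (2S)-5-[4-(4,5-dimethoxy-7-methylnaphthalen-1-yl)-3-hydroxybutanoyl]-2-methyl-4-oxopiperidine-1-carboxylate F7, a mixture at the carbinol carbon. Dess–Martin oxidation (CH2Cl2, NaHCO3, 0 °C) of the carbinol gives 17.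

Step 7. What may go wrong: the enamine can form and be acylated on either side of the ketone, so that acetylation at C3 competes with acetylation at C5, and the amine may reversibly open ring B at N–C2 and erode the stereocentre. Fallback (does not use 12; it sets out from commercial methyl (S)-3-aminobutanoate hydrochloride, free base C[C@H](N)CC(=O)OC, and comes back at 15): ring B is built with the acetyl group already in place. Conjugate addition of the free amine (Et3N, MeOH, 0 °C) to but-3-en-2-one gives methyl (S)-3-[(3-oxobutyl)amino]butanoate F8. This is protected at once with Boc2O to give methyl (S)-3-[(tert-butoxycarbonyl)(3-oxobutyl)amino]butanoate F9. KOtBu in THF at 0 °C then effects an intramolecular Claisen condensation in which the α-methylene of the ketone attacks the ester (six-membered ring, driven by formation of the β-diketone enolate). This gives 15 with the acetyl group necessarily on the carbon next to NCH2.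

Further compounds
F1 | step 9 | tert-butyl (2S)-2-methyl-4-oxo-5-(3-oxobutanoyl)piperidine-1-carboxylate | CC(C)(C)OC(=O)N1CC(C(=O)CC(C)=O)C(=O)C[C@@H]1C
F2 | step 9 | tert-butyl (S)-6,8-dihydroxy-3-methyl-3,4-dihydroisoquinoline-2(1H)-carboxylate | CC(C)(C)OC(=O)N1Cc2c(O)cc(O)cc2C[C@@H]1C
F3 | step 9 | tert-butyl (S)-6,8-dimethoxy-3-methyl-3,4-dihydroisoquinoline-2(1H)-carboxylate | CC(C)(C)OC(=O)N1Cc2c(OC)cc(OC)cc2C[C@@H]1C
F4 | step 9 | tert-butyl (S)-5-bromo-6,8-dimethoxy-3-methyl-3,4-dihydroisoquinoline-2(1H)-carboxylate | CC(C)(C)OC(=O)N1Cc2c(OC)cc(OC)c(Br)c2C[C@@H]1C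
F5 | step 9 | (4,5-dimethoxy-7-methylnaphthalen-1-yl)boronic acid | COc1ccc(B(O)O)c2cc(C)cc(OC)c12
F6 | step 8 | 2-(4,5-dimethoxy-7-methylnaphthalen-1-yl)acetaldehyde | O=CCc1ccc(OC)c2c(OC)cc(C)cc12
F7 | step 8 | tert-butyl (2S)-5-[4-(4,5-dimethoxy-7-methylnaphthalen-1-yl)-3-hydroxybutanoyl]-2-methyl-4-oxopiperidine-1-carboxylate | CC(C)(C)OC(=O)N1CC(C(=O)CC(O)Cc2ccc(OC)c3c(OC)cc(C)cc23)C(=O)C[C@@H]1C
F8 | step 7 | methyl (S)-3-[(3-oxobutyl)amino]butanoate | C[C@@H](CC(=O)OC)NCCC(C)=O
F9 | step 7 | methyl (S)-3-[(tert-butoxycarbonyl)(3-oxobutyl)amino]butanoate | C[C@@H](CC(=O)OC)N(CCC(C)=O)C(=O)OC(C)(C)C
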